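## Retrosynthetic overview

1. Target 19 ← lipase-catalysed acetylation of the secondary OH of diol 18 ← diol-directed titanium bromochlorination of the ring A alkene of spiro-diol 17.
2. Ring A (formed second) ← ring-closing metathesis of allyl/methallyl diene 16 ← chelation-controlled methallylation of β-hydroxy aldehyde 15 (sets C1).
3. Ring B (formed first) ← enantiospecific bromonium-induced cation–olefin cyclisation of the (Z)-tetrasubstituted allylic tert-butyl carbonate 11; the chair transition state sets C6 and carbonate capture sets C7.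
4. 11 ← acetoacetate chemistry: dianion alkylation with triflate 3, C-allylation, (E)-enol tosylate, methyl cross-coupling, ester reduction.
5. C10 ← catalytic enantioselective bromochlorination of prenol (first stereocenter).

Assumption: positions are numbered as in spiro[5.5]undecane (C1–C5 ring A, C6 spiro, C7–C11 ring B), and the Schiff-base ligand enantiomer in step 1 is the one that gives the (R)-bromide.

## Route

Step 1
Reactants: 1 3-methylbut-2-en-1-ol (prenol)
Product: 2 (2R)-2-bromo-3-chloro-3-methylbutan-1-ol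
Conditions: NBS, ClTi(OiPr)3, chiral tridentate Schiff-base ligand (salicylaldimine of a 2-amino-1,1-diarylalkan-1-ol, 20 mol %), hexanes, −20 °C
Reagents that add atoms: N-bromosuccinimide (O=C1CCC(=O)N1Br); chlorotitanium triisopropoxide (CC(C)O[Ti](Cl)(OC(C)C)OC(C)C)
Why: Titanium/Schiff-base-catalysed enantioselective bromochlorination of an allylic alcohol, in which titanium-bound chloride opens the bromonium ion at the tertiary carbon (anti addition) and the catalyst sets the C–Br center that becomes C10 (R).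

Step 2
Reactants: 2 (2R)-2-bromo-3-chloro-3-methylbutan-1-ol
Product: 3 (2R)-2-bromo-3-chloro-3-methylbutyl trifluoromethanesulfonate
Conditions: Tf2O, pyridine, CH2Cl2, −78 °C, used crude
Reagents that add atoms: trifluoromethanesulfonic anhydride (O=S(=O)(OS(=O)(=O)C(F)(F)F)C(F)(F)F)
Why: O-sulfonylation of the primary alcohol gives an electrophile reactive enough for coupling at −78 °C and leaves the stereocenter untouched.

Step 3
Reactants: 3 (2R)-2-bromo-3-chloro-3-methylbutyl trifluoromethanesulfonate; 4 methyl acetoacetate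
Product: 6 methyl (6R)-6-bromo-7-chloro-7-methyl-3-oxooctanoate, via methyl acetoacetate dianion 5 (not isolated)
Conditions: 4, NaH, THF, 0 °C; n-BuLi, 0 °C; then 3, −78 → −40 °C; H2O
Reagents that add atoms: none
Why: γ-Alkylation of the acetoacetate dianion by a primary triflate is fast at −78 °C, where elimination of the β-bromide does not compete, and the C–Br center is not involved.

Step 4
Reactants: 6 methyl (6R)-6-bromo-7-chloro-7-methyl-3-oxooctanoate
Product: 7 methyl (6R)-6-bromo-7-chloro-7-methyl-3-oxo-2-(prop-2-en-1-yl)octanoate (both C2 epimers)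
Conditions: allyl bromide, K2CO3, acetone, rt
Reagents that add atoms: allyl bromide (C=CCBr)
Why: C-allylation of the β-keto ester enolate under mild base installs the future C5–C4 unit; the labile C2 center is erased in the next step, and the neopentyl-type secondary bromide is too hindered to alkylate intramolecularly.

Step 5
Reactants: 7 methyl (6R)-6-bromo-7-chloro-7-methyl-3-oxo-2-(prop-2-en-1-yl)octanoate
Product: 8 methyl (2E,6R)-6-bromo-7-chloro-7-methyl-2-(prop-2-en-1-yl)-3-(tosyloxy)oct-2-enoate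
Conditions: TsCl, N-methylimidazole, Et3N, toluene, 0 °C → rt; minor (Z)-isomer removed by chromatography
Reagents that add atoms: p-toluenesulfonyl chloride (Cc1ccc(cc1)S(Cl)(=O)=O)
Why: Stereoselective enol tosylation of a β-keto ester under non-chelating amine conditions places the tosyloxy group trans to the ester, which fixes the geometry of the tetrasubstituted alkene.

Step 6
Reactants: 8 methyl (2E,6R)-6-bromo-7-chloro-7-methyl-2-(prop-2-en-1-yl)-3-(tosyloxy)oct-2-enoate
Product: 9 methyl (2Z,6R)-6-bromo-7-chloro-3,7-dimethyl-2-(prop-2-en-1-yl)oct-2-enoate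
Conditions: MeZnCl, Pd(OAc)2 (5 mol %), SPhos (10 mol %), THF, 40 °C
Reagents that add atoms: methylzinc chloride (C[Zn]Cl)
Why: Negishi cross-coupling of the activated enol tosylate proceeds with retention, so methyl ends cis to allyl and the chain cis to the ester, while the unactivated alkyl halides are inert to the palladium catalyst and to the organozinc.

Step 7
Reactants: 9 methyl (2Z,6R)-6-bromo-7-chloro-3,7-dimethyl-2-(prop-2-en-1-yl)oct-2-enoate
Product: 10 (2Z,6R)-6-bromo-7-chloro-3,7-dimethyl-2-(prop-2-en-1-yl)oct-2-en-1-ol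
Conditions: iBu2AlH (2.5 equiv), CH2Cl2, −78 °C
Reagents that add atoms: none
Why: 1,2-Reduction of the enoate by the aluminium hydride gives the allylic alcohol and restores the nucleophilicity of the tetrasubstituted alkene without touching the halides.

Step 8
Reactants: 10 (2Z,6R)-6-bromo-7-chloro-3,7-dimethyl-2-(prop-2-en-1-yl)oct-2-en-1-ol
Product: 11 tert-butyl (2Z,6R)-6-bromo-7-chloro-3,7-dimethyl-2-(prop-2-en-1-yl)oct-2-en-1-yl carbonate
Conditions: Boc2O, DMAP (10 mol %), CH2Cl2, rt
Reagents that add atoms: di-tert-butyl dicarbonate (CC(C)(C)OC(=O)OC(=O)OC(C)(C)C)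
Why: Acyl transfer to the primary alcohol installs a tert-butyl carbonate that will act as the internal oxygen nucleophile in the cyclisation.

Step 9
Reactants: 11 tert-butyl (2Z,6R)-6-bromo-7-chloro-3,7-dimethyl-2-(prop-2-en-1-yl)oct-2-en-1-yl carbonate
Product: 13 (4aR,6R,8aR)-6-bromo-5,5,8a-trimethyl-4a-(prop-2-en-1-yl)hexahydro-4H-benzo[d][1,3]dioxin-2-one, via bromonium ion 12 (not isolated)
Conditions: (CF3)2CHOH, 2,6-di-tert-butylpyridine, 0 °C → rt
Reagents that add atoms: none
Why: Solvolysis of the tertiary chloride with bromine participation gives the configurationally defined bromonium ion, which triggers a chair cation–olefin cyclisation; the (Z)-alkene geometry puts CH2O axial and allyl equatorial on C6, and the carbonate carbonyl captures the C7 cation anti to the new C–C bond with loss of isobutene, setting C7.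

Step 10
Reactants: 13 (4aR,6R,8aR)-6-bromo-5,5,8a-trimethyl-4a-(prop-2-en-1-yl)hexahydro-4H-benzo[d][1,3]dioxin-2-one
Product: 14 (1R,2R,4R)-4-bromo-2-(hydroxymethyl)-1,3,3-trimethyl-2-(prop-2-en-1-yl)cyclohexan-1-ol
Conditions: K2CO3 (cat.), MeOH, 0 °C → rt
Reagents that add atoms: none
Why: Base-catalysed transesterification of the cyclic carbonate with methanol frees the primary and tertiary alcohols under conditions too mild to displace the hindered secondary bromide.

Step 11
Reactants: 14 (1R,2R,4R)-4-bromo-2-(hydroxymethyl)-1,3,3-trimethyl-2-(prop-2-en-1-yl)cyclohexan-1-ol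
Product: 15 (1S,3R,6R)-3-bromo-6-hydroxy-2,2,6-trimethyl-1-(prop-2-en-1-yl)cyclohexane-1-carbaldehyde
Conditions: Dess–Martin periodinane, CH2Cl2, rt
Reagents that add atoms: none
Why: Dess–Martin oxidation converts the only oxidisable (primary) alcohol into the aldehyde, whose quaternary α-carbon cannot epimerise or eliminate (the change of the C1 descriptor is a priority effect only).

Step 12
Reactants: 15 (1S,3R,6R)-3-bromo-6-hydroxy-2,2,6-trimethyl-1-(prop-2-en-1-yl)cyclohexane-1-carbaldehyde
Product: 16 (1R,2R,4R)-4-bromo-2-[(1R)-1-hydroxy-3-methylbut-3-en-1-yl]-1,3,3-trimethyl-2-(prop-2-en-1-yl)cyclohexan-1-ol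
Conditions: CH2=C(CH3)CH2MgCl (3 equiv), THF, −78 °C; aq NH4Cl
Reagents that add atoms: 2-methylallylmagnesium chloride (CC(=C)C[Mg]Cl)
Why: Cram-chelate Grignard addition: the magnesium alkoxide of the tertiary OH chelates the aldehyde and the nucleophile enters from the allyl-CH2 side, away from the gem-dimethyl carbon, giving the (R)-carbinol at the future C1.

Step 13
Reactants: 16 (1R,2R,4R)-4-bromo-2-[(1R)-1-hydroxy-3-methylbut-3-en-1-yl]-1,3,3-trimethyl-2-(prop-2-en-1-yl)cyclohexan-1-ol
Product: 17 (1R,6R,7R,10R)-10-bromo-3,7,11,11-tetramethylspiro[5.5]undec-3-ene-1,7-diol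
Conditions: second-generation Grubbs catalyst RuCl2(=CHPh)(H2IMes)(PCy3) (5 mol %), CH2Cl2, 40 °C
Reagents that add atoms: none
Why: Ring-closing metathesis of the allyl and methallyl groups closes ring A as the trisubstituted C3=C4 cyclohexene with loss of ethene; free alcohols and the alkyl bromide are tolerated.

Step 14
Reactants: 17 (1R,6R,7R,10R)-10-bromo-3,7,11,11-tetramethylspiro[5.5]undec-3-ene-1,7-diol
Product: 18 (1R,3S,4S,6R,7R,10R)-4,10-dibromo-3-chloro-3,7,11,11-tetramethylspiro[5.5]undecane-1,7-diol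
Conditions: ClTi(OiPr)3 (1.2 equiv), then NBS (1.1 equiv), CH2Cl2, −20 → 0 °C
Reagents that add atoms: N-bromosuccinimide (O=C1CCC(=O)N1Br); chlorotitanium triisopropoxide (CC(C)O[Ti](Cl)(OC(C)C)OC(C)C)
Why: Titanium-mediated anti bromochlorination directed by the syn-1,3-diol: the six-membered titanate holds ring A in the chair with the C1 oxygen axial, chloride is delivered from titanium to the tertiary C3 on that face, and bromine adds to C4 from the opposite face, setting C3 (S) and C4 (S).

Step 15
Reactants: 18 (1R,3S,4S,6R,7R,10R)-4,10-dibromo-3-chloro-3,7,11,11-tetramethylspiro[5.5]undecane-1,7-diol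
Product: 19 (1R,3S,4S,6R,7R,10R)-4,10-dibromo-3-chloro-7-hydroxy-3,7,11,11-tetramethylspiro[5.5]undecan-1-yl acetate
Conditions: immobilised Candida antarctica lipase B (a lipase), vinyl acetate, MTBE, 45 °C
Reagents that add atoms: vinyl acetate (CC(=O)OC=C)
Why: Lipase-catalysed transesterification acylates only the secondary (1R) carbinol (the tertiary OH is not a lipase substrate and any C1 epimer is the slow-reacting sense), giving the monoacetate without base or risk to the halides.

## Compound list

1 | 3-methylbut-2-en-1-ol (prenol) | CC(C)=CCO | starting material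
2 | (2R)-2-bromo-3-chloro-3-methylbutan-1-ol | OC[C@@H](Br)C(C)(C)Cl | intermediate
3 | (2R)-2-bromo-3-chloro-3-methylbutyl trifluoromethanesulfonate | FC(F)(F)S(=O)(=O)OC[C@@H](Br)C(C)(C)Cl | intermediate
4 | methyl acetoacetate | COC(=O)CC(C)=O | starting material
5 | methyl acetoacetate dianion (sodium lithium salt) | [Na+].[Li+].[CH2-]C(=O)[CH-]C(=O)OC | intermediate
6 | methyl (6R)-6-bromo-7-chloro-7-methyl-3-oxooctanoate | COC(=O)CC(=O)CC[C@@H](Br)C(C)(C)Cl | intermediate
7 | methyl (6R)-6-bromo-7-chloro-7-methyl-3-oxo-2-(prop-2-en-1-yl)octanoate (both C2 epimers) | COC(=O)C(CC=C)C(=O)CC[C@@H](Br)C(C)(C)Cl | intermediate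
8 | methyl (2E,6R)-6-bromo-7-chloro-7-methyl-2-(prop-2-en-1-yl)-3-(tosyloxy)oct-2-enoate | COC(=O)/C(CC=C)=C(/OS(=O)(=O)c1ccc(C)cc1)CC[C@@H](Br)C(C)(C)Cl | intermediate
9 | methyl (2Z,6R)-6-bromo-7-chloro-3,7-dimethyl-2-(prop-2-en-1-yl)oct-2-enoate | COC(=O)/C(CC=C)=C(/C)CC[C@@H](Br)C(C)(C)Cl | intermediate
10 | (2Z,6R)-6-bromo-7-chloro-3,7-dimethyl-2-(prop-2-en-1-yl)oct-2-en-1-ol | OC/C(CC=C)=C(/C)CC[C@@H](Br)C(C)(C)Cl | intermediate
11 | tert-butyl (2Z,6R)-6-bromo-7-chloro-3,7-dimethyl-2-(prop-2-en-1-yl)oct-2-en-1-yl carbonate | CC(C)(C)OC(=O)OC/C(CC=C)=C(/C)CC[C@@H](Br)C(C)(C)Cl | intermediate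
12 | (3R)-3-[(3Z)-4-{[(tert-butoxycarbonyl)oxy]methyl}-3-methylhepta-3,6-dien-1-yl]-2,2-dimethylbromiran-1-ium chloride (bromonium ion from 11) | CC(C)(C)OC(=O)OC/C(CC=C)=C(/C)CC[C@H]1[Br+]C1(C)C.[Cl-] | intermediate
13 | (4aR,6R,8aR)-6-bromo-5,5,8a-trimethyl-4a-(prop-2-en-1-yl)hexahydro-4H-benzo[d][1,3]dioxin-2-one (cis-fused cyclic carbonate) | C=CC[C@@]12C(C)(C)[C@H](Br)CC[C@@]2(C)OC(=O)OC1 | intermediate
14 | (1R,2R,4R)-4-bromo-2-(hydroxymethyl)-1,3,3-trimethyl-2-(prop-2-en-1-yl)cyclohexan-1-ol | C=CC[C@]1(CO)C(C)(C)[C@H](Br)CC[C@@]1(C)O | intermediate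
15 | (1S,3R,6R)-3-bromo-6-hydroxy-2,2,6-trimethyl-1-(prop-2-en-1-yl)cyclohexane-1-carbaldehyde | C=CC[C@]1(C=O)C(C)(C)[C@H](Br)CC[C@@]1(C)O | intermediate
16 | (1R,2R,4R)-4-bromo-2-[(1R)-1-hydroxy-3-methylbut-3-en-1-yl]-1,3,3-trimethyl-2-(prop-2-en-1-yl)cyclohexan-1-ol | C=CC[C@]1([C@H](O)CC(C)=C)C(C)(C)[C@H](Br)CC[C@@]1(C)O | intermediate
17 | (1R,6R,7R,10R)-10-bromo-3,7,11,11-tetramethylspiro[5.5]undec-3-ene-1,7-diol | O[C@@H]1CC(C)=CC[C@@]12C(C)(C)[C@H](Br)CC[C@@]2(C)O | intermediate
18 | (1R,3S,4S,6R,7R,10R)-4,10-dibromo-3-chloro-3,7,11,11-tetramethylspiro[5.5]undecane-1,7-diol | O[C@@H]1C[C@](C)(Cl)[C@@H](Br)C[C@@]12C(C)(C)[C@H](Br)CC[C@@]2(C)O | intermediate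
19 | (1R,3S,4S,6R,7R,10R)-4,10-dibromo-3-chloro-7-hydroxy-3,7,11,11-tetramethylspiro[5.5]undecan-1-yl acetate | CC(=O)O[C@@H]1C[C@](C)(Cl)[C@@H](Br)C[C@@]12C(C)(C)[C@H](Br)CC[C@@]2(C)O | target

## Count and risks

Total step count: 15. Longest linear sequence: 15 steps (1 → 19).

The three steps most likely to fail:

Step 14 (ring A bromochlorination). The sense of addition rests on chloride delivery from the titanium diolate, and direct use of this reagent on a homoallylic diol is untested. An unassisted addition would be expected to give the other trans isomer or an ether from the tertiary OH. The fallback sets out from 17 and comes back at 18, and replaces direct chloride delivery by an oxygen tether. Boc2O/DMAP acylates only the secondary alcohol to give tert-butyl (1R,6R,7R,10R)-10-bromo-7-hydroxy-3,7,11,11-tetramethylspiro[5.5]undec-3-en-1-yl carbonate F5. NBS in MeCN at 0 °C then effects bromocarbonate cyclisation: the axial carbonate carbonyl captures C3 on its own face while bromine adds to C4 from the other, with loss of isobutene, giving the cyclic 1,3-carbonate of (1R,3S,4S,6R,7R,10R)-4,10-dibromo-3,7,11,11-tetramethylspiro[5.5]undecane-1,3,7-triol F6. Et4NCl in (CF3)2CHOH at 40 °C ionises the tertiary C3–O bond with participation of the anti bromine, and chloride returns to C3 with retention while CO2 is lost, giving 18.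

Step 9 (solvolytic cyclisation with carbonate capture). The C7 cation may lose a proton instead of being trapped, or the allylic carbonate may ionise. The fallback sets out from 10 and comes back at 14. Free alcohol 10 is solvolysed in (CF3)2CHOH with the same pyridine base; the chair cyclisation still sets C6, and proton loss gives [(1R,3R)-3-bromo-2,2-dimethyl-6-methylidene-1-(prop-2-en-1-yl)cyclohexyl]methanol F1 together with its ring-olefin isomer [(1R,5R)-5-bromo-2,6,6-trimethyl-1-(prop-2-en-1-yl)cyclohex-2-en-1-yl]methanol F2. Hydroxyl-directed epoxidation with VO(acac)2 and t-BuOOH delivers oxygen to the face of the axial CH2OH. This gives [(3R,4R,6R)-6-bromo-5,5-dimethyl-4-(prop-2-en-1-yl)-1-oxaspiro[2.5]octan-4-yl]methanol F3 from F1 and [(1S,2R,4R,6R)-4-bromo-1,3,3-trimethyl-2-(prop-2-en-1-yl)-7-oxabicyclo[4.1.0]heptan-2-yl]methanol F4 from F2. LiAlH4 at −20 °C opens each epoxide at its less substituted carbon, and both give diol 14.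

Step 15 (lipase acetylation). The C1 carbinol sits next to the spiro quaternary carbon and may be acylated too slowly by the enzyme. The fallback sets out from 18 and comes back at 19: chemical acyl transfer with Ac2O, DMAP (cat.) and pyridine in CH2Cl2 at rt, which still leaves the tertiary C7–OH untouched and makes no new compound (F0).

## Further compounds

F1 | step 9 | [(1R,3R)-3-bromo-2,2-dimethyl-6-methylidene-1-(prop-2-en-1-yl)cyclohexyl]methanol | C=CC[C@]1(CO)C(C)(C)[C@H](Br)CCC1=C
F2 | step 9 | [(1R,5R)-5-bromo-2,6,6-trimethyl-1-(prop-2-en-1-yl)cyclohex-2-en-1-yl]methanol | C=CC[C@]1(CO)C(C)(C)[C@H](Br)CC=C1C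
F3 | step 9 | [(3R,4R,6R)-6-bromo-5,5-dimethyl-4-(prop-2-en-1-yl)-1-oxaspiro[2.5]octan-4-yl]methanol | C=CC[C@]1(CO)C(C)(C)[C@H](Br)CC[C@]12CO2
F4 | step 9 | [(1S,2R,4R,6R)-4-bromo-1,3,3-trimethyl-2-(prop-2-en-1-yl)-7-oxabicyclo[4.1.0]heptan-2-yl]methanol | C=CC[C@]1(CO)C(C)(C)[C@H](Br)C[C@H]2O[C@@]12C
F5 | step 14 | tert-butyl (1R,6R,7R,10R)-10-bromo-7-hydroxy-3,7,11,11-tetramethylspiro[5.5]undec-3-en-1-yl carbonate | CC(C)(C)OC(=O)O[C@@H]1CC(C)=CC[C@@]12C(C)(C)[C@H](Br)CC[C@@]2(C)O
F6 | step 14 | cyclic 1,3-carbonate of (1R,3S,4S,6R,7R,10R)-4,10-dibromo-3,7,11,11-tetramethylspiro[5.5]undecane-1,3,7-triol | O=C3O[C@@H]1C[C@](C)(O3)[C@@H](Br)C[C@@]12C(C)(C)[C@H](Br)CC[C@@]2(C)O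
F0 | step 15 | none | none
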